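**Retrosynthetic overview**

1. The target is a (2S)-flavanone (naringenin unit) whose ring B carbon C3' is bonded to C6 of an apigenin unit. The last operations are hydrogenolysis of six benzyl ethers and oxidation of a C4 methyl ether to the C4 ketone.
2. Feature used: in ring C the bonds O1–C2 and C3–C4 flank the C2–C3 unit, which is the vinyl group of a ring B styrene, and C4 sits on ring A ortho to the phenolic O1. Ring C is therefore cut into an ortho-quinone methide (O1, C8a, C4a, C4; from a salicylaldehyde and trimethyl orthoformate) and the styrene, joined in a three-component (4+2) annulation under a confined chiral acid.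
3. The styrene already carries the finished flavone. Its biaryl bond (ring B C3' to flavone C6) comes from a Suzuki–Miyaura coupling of 6-iodoapigenin tribenzyl ether with a 2-benzyloxy-5-vinylphenyl boronate.
4. The iodide comes from apigenin (dibenzylation, iodination ortho to the chelated 5-OH, benzylation), the boronate from 3-bromo-4-hydroxybenzaldehyde, and the salicylaldehyde from 2,4,6-trihydroxybenzaldehyde.
5. Ring order: the flavone rings come with apigenin, the biaryl bond follows, and flavanone ring C is closed last.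

Key step: step 9

Assumptions: apigenin is bought. The biaryl axis has no descriptor in the target and is treated as configurationally labile. C4 of compound 15 is written as the 2,4-cis (4S) epimer for definiteness and is removed in step 10.

**Route**

Step 1
Reactants: 1 2,4,6-trihydroxybenzaldehyde
Product: 2 2,4-bis(benzyloxy)-6-hydroxybenzaldehyde
Conditions: BnBr (2.05 equiv), K2CO3, DMF, 0 °C to rt
Reagents that add atoms: benzyl bromide, BrCc1ccccc1
Why: Williamson etherification takes the 4-OH and one ortho OH, and the remaining ortho OH is held in a hydrogen bond to the formyl oxygen and is the least nucleophilic, so two equivalents of benzyl bromide should stop at the dibenzyl ether.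

Step 2
Reactants: 3 3-bromo-4-hydroxybenzaldehyde
Product: 4 4-(benzyloxy)-3-bromobenzaldehyde
Conditions: BnBr, K2CO3, DMF, rt
Reagents that add atoms: benzyl bromide, BrCc1ccccc1
Why: Williamson etherification of an acidic para-formyl phenol, with no competing nucleophilic site.

Step 3
Reactants: 4 4-(benzyloxy)-3-bromobenzaldehyde
Product: 5 4-(benzyloxy)-3-(4,4,5,5-tetramethyl-1,3,2-dioxaborolan-2-yl)benzaldehyde
Conditions: B2pin2, PdCl2(dppf) (3 mol %), KOAc, 1,4-dioxane, 90 °C
Reagents that add atoms: bis(pinacolato)diboron, CC1(C)OB(OC1(C)C)B1OC(C)(C)C(C)(C)O1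
Why: Miyaura borylation of an aryl bromide with the weak base KOAc tolerates the aldehyde and the benzyl ether.

Step 4
Reactants: 5 4-(benzyloxy)-3-(4,4,5,5-tetramethyl-1,3,2-dioxaborolan-2-yl)benzaldehyde
Product: 6 2-[2-(benzyloxy)-5-ethenylphenyl]-4,4,5,5-tetramethyl-1,3,2-dioxaborolane
Conditions: Ph3PCH3Br, KOtBu, THF, 0 °C
Reagents that add atoms: methyltriphenylphosphonium bromide, C[P+](c1ccccc1)(c1ccccc1)c1ccccc1.[Br-]
Why: Wittig methylenation of the aldehyde; aryl pinacol boronates survive a non-stabilised ylide at 0 °C, and making the styrene here keeps the ylide away from the flavone.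

Step 5
Reactants: 7 apigenin (5,7-dihydroxy-2-(4-hydroxyphenyl)-4H-chromen-4-one)
Product: 8 7-(benzyloxy)-2-[4-(benzyloxy)phenyl]-5-hydroxy-4H-chromen-4-one
Conditions: BnBr (2.2 equiv), K2CO3, DMF, rt
Reagents that add atoms: benzyl bromide, BrCc1ccccc1
Why: Williamson etherification of the two acidic phenols at C7 and C4', while the 5-OH, chelated to the C4 carbonyl, stays free under mild conditions.

Step 6
Reactants: 8 7-(benzyloxy)-2-[4-(benzyloxy)phenyl]-5-hydroxy-4H-chromen-4-one
Product: 9 7-(benzyloxy)-2-[4-(benzyloxy)phenyl]-5-hydroxy-6-iodo-4H-chromen-4-one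
Conditions: TlOAc, I2, CH2Cl2, rt
Reagents that add atoms: iodine, II
Why: Electrophilic ortho-iodination of a phenol through its thallium phenoxide, which delivers iodine to C6, the only carbon ortho to the free 5-OH, and not to C8, which is para to it.

Step 7
Reactants: 9 7-(benzyloxy)-2-[4-(benzyloxy)phenyl]-5-hydroxy-6-iodo-4H-chromen-4-one
Product: 10 5,7-bis(benzyloxy)-2-[4-(benzyloxy)phenyl]-6-iodo-4H-chromen-4-one
Conditions: BnBr, K2CO3, Bu4NI (cat.), DMF, 70 °C
Reagents that add atoms: benzyl bromide, BrCc1ccccc1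
Why: Williamson etherification under more forcing conditions overcomes the hydrogen bond of the 5-OH, and the aryl iodide and flavone are inert to carbonate.

Step 8
Reactants: 10 5,7-bis(benzyloxy)-2-[4-(benzyloxy)phenyl]-6-iodo-4H-chromen-4-one, 6 2-[2-(benzyloxy)-5-ethenylphenyl]-4,4,5,5-tetramethyl-1,3,2-dioxaborolane
Product: 11 5,7-bis(benzyloxy)-6-[2-(benzyloxy)-5-ethenylphenyl]-2-[4-(benzyloxy)phenyl]-4H-chromen-4-one
Conditions: Pd(OAc)2 (5 mol %), SPhos (10 mol %), K3PO4, toluene/H2O, 90 °C, BHT (trace)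
Reagents that add atoms: none
Why: Suzuki–Miyaura coupling to a tri-ortho-substituted biaryl, for which the bulky electron-rich biarylphosphine SPhos is suited; transmetalation of the boronate should outrun Heck-type insertion of the vinyl group.

Step 9
Reactants: 2 2,4-bis(benzyloxy)-6-hydroxybenzaldehyde, 12 trimethyl orthoformate, 11 5,7-bis(benzyloxy)-6-[2-(benzyloxy)-5-ethenylphenyl]-2-[4-(benzyloxy)phenyl]-4H-chromen-4-one
Product: 15 6-{2-(benzyloxy)-5-[(2S,4S)-5,7-bis(benzyloxy)-4-methoxychroman-2-yl]phenyl}-5,7-bis(benzyloxy)-2-[4-(benzyloxy)phenyl]-4H-chromen-4-one, via dimethyl acetal 13 (not isolated), via methoxy ortho-quinone methide 14 (not isolated)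
Conditions: 12 (3 equiv), chiral imidodiphosphorimidate acid (IDPi: two 3,3'-bis[3,5-bis(trifluoromethyl)phenyl]-BINOL units, N-triflyl groups; antipode chosen for 2S; 10 mol %), CH2Cl2, −40 °C, slow addition of 2 (1.3 equiv) to 11
Reagents that add atoms: none
Why: Proposed new method: the acid and orthoformate 12 convert aldehyde 2 into acetal 13, which loses methanol to the ortho-hydroxybenzylic oxocarbenium ion (O-protonated 14) held as an ion pair with the confined chiral anion; the terminal carbon of styrene 11 adds to this carbon (C3–C4 bond) and the ring A phenol oxygen then captures the 4-benzyloxy-stabilised benzylic cation (O1–C2 bond), so ring C is closed by a stepwise polar (4+2) annulation, carbon–carbon bond first and six-membered C–O ring closure second. The closest known reactions are the achiral acid-catalysed three-component synthesis of 2-aryl-4-alkoxychromans from salicylaldehydes, orthoformates and styrenes, and the chiral phosphoric acid-catalysed (4+2) reactions of ortho-quinone methides with styrenes; the enantioselective three-component version on a trioxygenated, methoxy-substituted ortho-quinone methide is the untested part. C2 (S) is to be controlled by the catalyst, which selects the face of the oxocarbenium carbon and, through a chair-like closure with aryl and methoxy groups pseudo-equatorial (2,4-cis), relays that choice to C2; C4 (S as drawn) is set in the same event and is erased in step 10. The step needs C–C bonding at the terminal alkene carbon, secured by the para-benzyloxy group that stabilises the cation at C2, and chemoselectivity for the styrene over the flavone C2=C3 bond (a deactivated vinylogous ester) and over Friedel–Crafts attack by the ring A carbons of 13 and 15, which slow addition of 2 and low temperature are meant to suppress. Because the two epimers that arise from one face of the oxocarbenium ion differ in configuration at C2, the diastereomers are to be separated and only material of 2S configuration carried into step 10; the low temperature also guards C2 against re-ionisation of the para-alkoxybenzylic C2–O1 bond.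

Step 10
Reactants: 15 6-{2-(benzyloxy)-5-[(2S,4S)-5,7-bis(benzyloxy)-4-methoxychroman-2-yl]phenyl}-5,7-bis(benzyloxy)-2-[4-(benzyloxy)phenyl]-4H-chromen-4-one
Product: 16 6-{2-(benzyloxy)-5-[(2S)-5,7-bis(benzyloxy)-4-oxochroman-2-yl]phenyl}-5,7-bis(benzyloxy)-2-[4-(benzyloxy)phenyl]-4H-chromen-4-one
Conditions: DDQ (1.3 equiv), CH2Cl2/pH 7 aqueous buffer, 0 °C to rt
Reagents that add atoms: water, O
Why: DDQ oxidation of an electron-rich benzylic ether (the reaction type that removes dimethoxybenzyl ethers): hydride is taken from C4–H, which is benzylic to the 2,4,6-trioxygenated ring A and alpha to the methoxy oxygen, water adds to the oxocarbenium ion and the hemiketal loses methanol, while C2–H, benzylic only to the mono-alkoxy ring B, and the aryl benzyl ethers should react far more slowly, so C2 stays S.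

Step 11
Reactants: 16 6-{2-(benzyloxy)-5-[(2S)-5,7-bis(benzyloxy)-4-oxochroman-2-yl]phenyl}-5,7-bis(benzyloxy)-2-[4-(benzyloxy)phenyl]-4H-chromen-4-one
Product: 17 6-{5-[(2S)-5,7-dihydroxy-4-oxochroman-2-yl]-2-hydroxyphenyl}-5,7-dihydroxy-2-(4-hydroxyphenyl)-4H-chromen-4-one (CNP0277421.1)
Conditions: H2 (1 atm), Pd/C (10%), THF/MeOH, rt, stopped at full debenzylation
Reagents that add atoms: none
Why: Hydrogenolysis of six aryl benzyl ethers over Pd/C in neutral medium, under which the flavone C2=C3 bond, the two C4 ketones and the flavanone C2–O1 bond should survive and C2 cannot epimerise, since no base or strong acid is present.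

**Compound list**

1 | 2,4,6-trihydroxybenzaldehyde | O=Cc1c(O)cc(O)cc1O | starting material
2 | 2,4-bis(benzyloxy)-6-hydroxybenzaldehyde | O=Cc1c(O)cc(OCc2ccccc2)cc1OCc1ccccc1 | intermediate
3 | 3-bromo-4-hydroxybenzaldehyde | O=Cc1ccc(O)c(Br)c1 | starting material
4 | 4-(benzyloxy)-3-bromobenzaldehyde | O=Cc1ccc(OCc2ccccc2)c(Br)c1 | intermediate
5 | 4-(benzyloxy)-3-(4,4,5,5-tetramethyl-1,3,2-dioxaborolan-2-yl)benzaldehyde | O=Cc1ccc(OCc2ccccc2)c(B2OC(C)(C)C(C)(C)O2)c1 | intermediate
6 | 2-[2-(benzyloxy)-5-ethenylphenyl]-4,4,5,5-tetramethyl-1,3,2-dioxaborolane | C=Cc1ccc(OCc2ccccc2)c(B2OC(C)(C)C(C)(C)O2)c1 | intermediate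
7 | apigenin, 5,7-dihydroxy-2-(4-hydroxyphenyl)-4H-chromen-4-one | O=c1cc(-c2ccc(O)cc2)oc2cc(O)cc(O)c12 | starting material
8 | 7-(benzyloxy)-2-[4-(benzyloxy)phenyl]-5-hydroxy-4H-chromen-4-one | O=c1cc(-c2ccc(OCc3ccccc3)cc2)oc2cc(OCc3ccccc3)cc(O)c12 | intermediate
9 | 7-(benzyloxy)-2-[4-(benzyloxy)phenyl]-5-hydroxy-6-iodo-4H-chromen-4-one | O=c1cc(-c2ccc(OCc3ccccc3)cc2)oc2cc(OCc3ccccc3)c(I)c(O)c12 | intermediate
10 | 5,7-bis(benzyloxy)-2-[4-(benzyloxy)phenyl]-6-iodo-4H-chromen-4-one | O=c1cc(-c2ccc(OCc3ccccc3)cc2)oc2cc(OCc3ccccc3)c(I)c(OCc3ccccc3)c12 | intermediate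
11 | 5,7-bis(benzyloxy)-6-[2-(benzyloxy)-5-ethenylphenyl]-2-[4-(benzyloxy)phenyl]-4H-chromen-4-one | C=Cc1ccc(OCc2ccccc2)c(-c2c(OCc3ccccc3)cc3oc(-c4ccc(OCc5ccccc5)cc4)cc(=O)c3c2OCc2ccccc2)c1 | intermediate
12 | trimethyl orthoformate | COC(OC)OC | starting material
13 | 3,5-bis(benzyloxy)-2-(dimethoxymethyl)phenol (dimethyl acetal of 2) | COC(OC)c1c(O)cc(OCc2ccccc2)cc1OCc1ccccc1 | intermediate
14 | 3,5-bis(benzyloxy)-6-(methoxymethylidene)cyclohexa-2,4-dien-1-one (methoxy ortho-quinone methide, reacting as its O-protonated ion pair; exocyclic double-bond geometry not fixed) | COC=C1C(=O)C=C(OCc2ccccc2)C=C1OCc1ccccc1 | intermediate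
15 | 6-{2-(benzyloxy)-5-[(2S,4S)-5,7-bis(benzyloxy)-4-methoxychroman-2-yl]phenyl}-5,7-bis(benzyloxy)-2-[4-(benzyloxy)phenyl]-4H-chromen-4-one | CO[C@H]1C[C@@H](c2ccc(OCc3ccccc3)c(-c3c(OCc4ccccc4)cc4oc(-c5ccc(OCc6ccccc6)cc5)cc(=O)c4c3OCc3ccccc3)c2)Oc2cc(OCc3ccccc3)cc(OCc3ccccc3)c21 | intermediate
16 | 6-{2-(benzyloxy)-5-[(2S)-5,7-bis(benzyloxy)-4-oxochroman-2-yl]phenyl}-5,7-bis(benzyloxy)-2-[4-(benzyloxy)phenyl]-4H-chromen-4-one | O=C1C[C@@H](c2ccc(OCc3ccccc3)c(-c3c(OCc4ccccc4)cc4oc(-c5ccc(OCc6ccccc6)cc5)cc(=O)c4c3OCc3ccccc3)c2)Oc2cc(OCc3ccccc3)cc(OCc3ccccc3)c21 | intermediate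
17 | 6-{5-[(2S)-5,7-dihydroxy-4-oxochroman-2-yl]-2-hydroxyphenyl}-5,7-dihydroxy-2-(4-hydroxyphenyl)-4H-chromen-4-one | O=C1C[C@@H](c2ccc(O)c(-c3c(O)cc4oc(-c5ccc(O)cc5)cc(=O)c4c3O)c2)Oc2cc(O)cc(O)c21 | target

**Step count and risks**

Total steps: 11. Longest linear sequence: 7 steps (apigenin 7 through steps 5, 6, 7, 8, 9, 10 and 11 to 17).

Steps most likely to fail:

1. Step 9 (key step). The catalyst may give poor facial control in the annulation, and the acid may be buffered by the basic flavone carbonyl. The cation may also be diverted into Friedel–Crafts oligomerisation through the electron-rich ring A carbons or into cationic polymerisation of the styrene, and C2 may racemise by re-ionisation of the C2–O1 bond. The fallback uses known chemistry and sets out from iodide 10 and boronate 5. Suzuki–Miyaura coupling (Pd(OAc)2, SPhos, K3PO4, toluene/H2O, 90 °C) should give 4-(benzyloxy)-3-{5,7-bis(benzyloxy)-2-[4-(benzyloxy)phenyl]-4-oxo-4H-chromen-6-yl}benzaldehyde F1. Claisen–Schmidt condensation with commercial 1-[2,4-bis(benzyloxy)-6-hydroxyphenyl]ethanone (KOH, EtOH/THF, rt) should then give (E)-1-[2,4-bis(benzyloxy)-6-hydroxyphenyl]-3-{4-(benzyloxy)-3-[5,7-bis(benzyloxy)-2-(4-benzyloxyphenyl)-4-oxo-4H-chromen-6-yl]phenyl}prop-2-en-1-one F2. Oxa-Michael ring closure (NaOAc, EtOH, reflux) should give racemic 6-{2-(benzyloxy)-5-[5,7-bis(benzyloxy)-4-oxochroman-2-yl]phenyl}-5,7-bis(benzyloxy)-2-[4-(benzyloxy)phenyl]-4H-chromen-4-one F3. Preparative chromatography on a chiral stationary phase then separates the enantiomers, and the 2S enantiomer is compound 16, where the route is rejoined before step 11.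

2. Step 10. Hydride abstraction may also occur at C2–H, the flavanone may be oxidised further, or the acidic hydroquinone by-product may open the ring at C2. The fallback sets out from 15 and replaces hydride abstraction by solvolysis and alcohol oxidation. Mild acid in wet solvent (PPTS, acetone/H2O, rt, dilute) should exchange the C4 methoxy group for hydroxyl through the ring A-stabilised cation and give 6-{2-(benzyloxy)-5-[(2S)-5,7-bis(benzyloxy)-4-hydroxychroman-2-yl]phenyl}-5,7-bis(benzyloxy)-2-[4-(benzyloxy)phenyl]-4H-chromen-4-one F4 as a mixture of C4 epimers. Oxidation with Dess–Martin periodinane (NaHCO3, CH2Cl2, 0 °C) then leads to compound 16.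

3. Step 8. Transmetalation at the iodide flanked by two benzyloxy groups may be slow, so that protodeboronation of 6, reduction of the iodide or Heck-type reaction of the vinyl group takes over. The fallback sets out from 9 and 6 and moves the coupling ahead of the last benzylation, so that one flanking group is only a phenoxide. Suzuki–Miyaura coupling (Pd(OAc)2, SPhos, K3PO4, toluene/H2O, 90 °C) should give 7-(benzyloxy)-6-[2-(benzyloxy)-5-ethenylphenyl]-2-[4-(benzyloxy)phenyl]-5-hydroxy-4H-chromen-4-one F5. Benzylation of the 5-OH (BnBr, K2CO3, DMF, 70 °C) then gives compound 11.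

**Further compounds**

F1 | step 9 | 4-(benzyloxy)-3-{5,7-bis(benzyloxy)-2-[4-(benzyloxy)phenyl]-4-oxo-4H-chromen-6-yl}benzaldehyde | O=Cc1ccc(OCc2ccccc2)c(-c2c(OCc3ccccc3)cc3oc(-c4ccc(OCc5ccccc5)cc4)cc(=O)c3c2OCc2ccccc2)c1
F2 | step 9 | (E)-1-[2,4-bis(benzyloxy)-6-hydroxyphenyl]-3-{4-(benzyloxy)-3-[5,7-bis(benzyloxy)-2-(4-benzyloxyphenyl)-4-oxo-4H-chromen-6-yl]phenyl}prop-2-en-1-one | O=C(/C=C/c1ccc(OCc2ccccc2)c(-c2c(OCc3ccccc3)cc3oc(-c4ccc(OCc5ccccc5)cc4)cc(=O)c3c2OCc2ccccc2)c1)c1c(O)cc(OCc2ccccc2)cc1OCc1ccccc1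
F3 | step 9 | racemic 6-{2-(benzyloxy)-5-[5,7-bis(benzyloxy)-4-oxochroman-2-yl]phenyl}-5,7-bis(benzyloxy)-2-[4-(benzyloxy)phenyl]-4H-chromen-4-one | O=C1CC(c2ccc(OCc3ccccc3)c(-c3c(OCc4ccccc4)cc4oc(-c5ccc(OCc6ccccc6)cc5)cc(=O)c4c3OCc3ccccc3)c2)Oc2cc(OCc3ccccc3)cc(OCc3ccccc3)c21
F4 | step 10 | 6-{2-(benzyloxy)-5-[(2S)-5,7-bis(benzyloxy)-4-hydroxychroman-2-yl]phenyl}-5,7-bis(benzyloxy)-2-[4-(benzyloxy)phenyl]-4H-chromen-4-one (C4 epimers) | OC1C[C@@H](c2ccc(OCc3ccccc3)c(-c3c(OCc4ccccc4)cc4oc(-c5ccc(OCc6ccccc6)cc5)cc(=O)c4c3OCc3ccccc3)c2)Oc2cc(OCc3ccccc3)cc(OCc3ccccc3)c21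
F5 | step 8 | 7-(benzyloxy)-6-[2-(benzyloxy)-5-ethenylphenyl]-2-[4-(benzyloxy)phenyl]-5-hydroxy-4H-chromen-4-one | C=Cc1ccc(OCc2ccccc2)c(-c2c(OCc3ccccc3)cc3oc(-c4ccc(OCc5ccccc5)cc4)cc(=O)c3c2O)c1
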